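Late in the red run Z creeps from 64.9% at 25.0 min to 86.0% at 60.0 min. D takes Q one for one into L, and its charge can take at most 2.00% of Q, so the level under the curve of Z is 98.0%. Near that level the percentage of Z says little, so the thing to follow is the fraction of Q left. Its negative logarithm, the depth, is the axis of a pseudo-first-order plot.

common to all: Q 0.19 M

|  | D | G | remark | time |
|---|---|---|---|---|
| red | 3.8 mM | 4.2 mol% | run made earlier |  |
| violet | 3.8 mM | 6.7 mol% | run made earlier |  |
| east | 3.80 mM | 5 mol% |  | 1.0 h |
| south-west | 3.80 mM | 8 mol% |  | 0.25 h |

| red: time / min | red: Z / % | violet: time / min | violet: Z / % |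
|---|---|---|---|
| 5.00 | 22.1 | 5.00 | 26.9 |
| 12.0 | 42.2 | 12.0 | 50.4 |
| 25.0 | 64.9 | 25.0 | 75.1 |
| 60.0 | 86.0 | 60.0 | 92.5 |

(each reading ± 0.3 percentage points)

- reactions considered so far: G -> 2 E; Q + E -> X + Z; Q + X -> Z + X; 2 X -> J; D + Q -> L

- the flask that ends with the higher amount of Z, in percent of the Q charged, or "neither" when 2 percentage points or less lies between them (east / south-west / neither)
- final Z, as a percentage of the Q charged, in east
- final Z, as a percentage of the Q charged, in south-west

Counting D as already turned into L, the depth slope of the red run reads 0.0552 min⁻¹ up to its first reading and 0.0290 min⁻¹ between its last two readings, less than over the first stretch, so the plot bends. The violet run passes half of the charge as Z by 12.0 min.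

At 60.0 min the red run stands at depth 2.12 and the violet run at 2.90. X is made in proportion to G and lost in pairs, so my own reckoning reads depth against the root of the loading. East runs for the same time at a loading between the two, which gives 2.39, the depth of east at its end, and so Z of 88.8%.

For south-west, chords between the readings on either side of 15 min put red at 0.704 and violet at 0.911. Carrying the line beyond violet to 8 mol% gives depth 1.00 and Z of 61.3%, an extrapolation and so the weaker figure.

The forecast, by its own decay fit and not by these interpolations, says 88.9% for east and 61.3% for south-west, and names east: “its longer time outweighs the lower G”.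

The flask gives 88.9% in east and 61.8% in south-west, so east stands higher by 27 percentage points.

    G → 2 E (k = 4.96 × 10⁻⁴ s⁻¹)
    Q + E → X + Z (k = 3.09 × 10⁵ M⁻¹ s⁻¹)
    Q + X → Z + X, rate k3*[X]*[Q] (k = 3210 M⁻¹ s⁻¹)
    2 X → J (k = 6.30 × 10⁷ M⁻¹ s⁻¹)
    D + Q → L (k = 0.0699 M⁻¹ s⁻¹)

East is still moving at its end, with 17% of its G and 9.09% of its Q left, and ten times as long brings Z to 96.5%. Stretched by the root of the G concentration, the depth of east, 2.39, gives 4.49% of Q left for a flask like east at 0.32 M of Q, with the loading of G held and D at 0.0119 equiv. That flask holds 4.2% after 1.00 h.

The numbers in the tables come from a simulation with made-up constants, and the scatter is random.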